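## Retrosynthetic overview

1. The carbinol-derived C–Cl bond is made last: target ⇐ an equatorial allylic cyclohexanol (both bromines and the other chlorine already in place) by SN2 deoxychlorination with inversion.
2. The cyclohexane, the only ring of the target, ⇐ bromonium-initiated cation–diene cyclisation of an acyclic C10 (Z)-chlorodienyl borate. This one event forms the ring C–C bond, the ring C–Br, the axial C–Cl and the Z-2-bromoethylidene group.
3. The acyclic C10 chain ⇐ late union of two C5 fragments by catalytic asymmetric prenylboration. The O–B bond formed in the union serves as in situ protection during ring closure, which is run in the same flask.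
4. Fragment A, a (Z)-chlorodienal ⇐ prop-2-yn-1-ol (anti-vinylmagnesiation/chlorination, then oxidation). Fragment B, a tertiary allylboronate ⇐ prenol (carbonate, then copper-catalysed SN2' borylation).
5. Ring order: one carbocycle only, closed directly after the fragment union.

Assumption: the SMILES is read as (1Z,2S,4S,6S)-4-bromo-1-(2-bromoethylidene)-2,6-dichloro-3,3-dimethylcyclohexane, with the two C–Cl bonds cis to each other and trans to the ring C–Br, and CH2Br on the side of the CHCl carbon that neighbours CMe2.

## Route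

Step 1
Reactants: 1 3-methylbut-2-en-1-ol (prenol)
Product: 2 methyl 3-methylbut-2-en-1-yl carbonate
Conditions: ClCO2Me, pyridine, CH2Cl2, 0 °C
Reagents that add atoms: methyl chloroformate COC(=O)Cl
Why: Nucleophilic acyl substitution at the chloroformate (carbonate formation) turns the primary allylic alcohol into the leaving group needed for allylic substitution, and no stereocentre is involved.

Step 2
Reactants: 2 methyl 3-methylbut-2-en-1-yl carbonate
Product: 3 4,4,5,5-tetramethyl-2-(2-methylbut-3-en-2-yl)-1,3,2-dioxaborolane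
Conditions: B2pin2 (1.1 equiv), CuCl (5 mol%), 1,3-dimesitylimidazolium chloride (5 mol%), NaOtBu (15 mol%), THF, 0 °C to rt
Reagents that add atoms: bis(pinacolato)diboron CC1(C)OB(OC1(C)C)B1OC(C)(C)C(C)(C)O1
Why: Copper-catalysed allylic borylation (formal SN2' substitution) adds the NHC–Cu–Bpin species across the alkene with boron on the γ carbon and β-eliminates the carbonate, so the transposed tertiary allylboronate is formed without any stereocentre.

Step 3
Reactants: 4 prop-2-yn-1-ol
Product: 6 (2Z)-2-(chloromethylidene)but-3-en-1-ol, via magnesium chelate 5 (not isolated)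
Conditions: CH2=CHMgBr (3 equiv), CuBr·SMe2 (10 mol%), THF, −20 to 0 °C; then N-chlorosuccinimide (2.2 equiv), −40 °C to rt; aq NH4Cl
Reagents that add atoms: vinylmagnesium bromide C=C[Mg]Br; N-chlorosuccinimide O=C1CCC(=O)N1Cl
Why: Copper-catalysed anti-carbomagnesiation of the propargylic alkoxide puts the vinyl group on C-2 and magnesium on C-3 inside a five-membered chelate, and electrophilic chlorination of that C–Mg bond with retention leaves Cl cis to CH2OH, which fixes the Z chloroalkene.

Step 4
Reactants: 6 (2Z)-2-(chloromethylidene)but-3-en-1-ol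
Product: 7 (2Z)-2-(chloromethylidene)but-3-enal
Conditions: activated MnO2 (excess), PhMe, 0 °C; filtered, cold solution used at once
Reagents that add atoms: none
Why: MnO2 oxidises only the allylic primary alcohol (allylic oxidation) under neutral conditions, so the Z chloroalkene and the diene are untouched, and the 2-formyl diene is kept cold and used immediately to outrun Diels–Alder dimerisation.

Step 5
Reactants: 7 (2Z)-2-(chloromethylidene)but-3-enal; 3 4,4,5,5-tetramethyl-2-(2-methylbut-3-en-2-yl)-1,3,2-dioxaborolane
Product: 10 (1R,2Z,3S,5S)-5-bromo-2-(2-bromoethylidene)-3-chloro-4,4-dimethylcyclohexan-1-ol, via dienyl borate 8 (not isolated), via cyclohexyl borate 9 (not isolated)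
Conditions: 3 (0.9 equiv), (R)-3,3'-bis(2,4,6-triisopropylphenyl)-1,1'-binaphthalene-2,2'-diyl hydrogen phosphate (5 mol%), PhMe, −30 °C; solvent exchanged for MeNO2–CH2Cl2; Br2 (1.0 equiv), SnBr4 (0.3 equiv), −30 °C; aq NaHCO3–Na2S2O3
Reagents that add atoms: bromine BrBr
Why: Brønsted-acid-catalysed allylboration through a closed chair transition state joins the two C5 fragments with allylic transposition (linear prenyl group) and Re-face attack sets the R carbinol centre, after which the bulky, non-nucleophilic O–Bpin group sits equatorial in the chair transition state of the bromonium-initiated cation–diene cyclisation (bromonium formation being reversible), so that anti addition places Br equatorial and cis to oxygen, the Z-chlorovinyl terminus becomes the axial C–Cl trans to both, and bromide returns to the primary allyl terminus on the side away from the equatorial oxygen (A(1,3) strain) to give the Z bromoethylidene.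

Step 6
Reactants: 10 (1R,2Z,3S,5S)-5-bromo-2-(2-bromoethylidene)-3-chloro-4,4-dimethylcyclohexan-1-ol
Product: 11 (1Z,2S,4S,6S)-4-bromo-1-(2-bromoethylidene)-2,6-dichloro-3,3-dimethylcyclohexane
Conditions: PPh3 and Cl3CC(O)CCl3 premixed in CH2Cl2 at −30 °C; then 10, −30 to 0 °C
Reagents that add atoms: hexachloroacetone ClC(Cl)(Cl)C(=O)C(Cl)(Cl)Cl
Why: Appel-type deoxychlorination activates the equatorial allylic alcohol as an alkoxyphosphonium ion with the preformed chlorophosphonium salt (no free phosphine to attack the allylic bromide), and its chloride counter-ion displaces it in an SN2 reaction with inversion, giving the axial C–Cl (S) cis to the other chlorine and trans to bromine.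

## Compound list

1 | 3-methylbut-2-en-1-ol (prenol) | CC(C)=CCO | starting material
2 | methyl 3-methylbut-2-en-1-yl carbonate | COC(=O)OCC=C(C)C | intermediate
3 | 4,4,5,5-tetramethyl-2-(2-methylbut-3-en-2-yl)-1,3,2-dioxaborolane | C=CC(C)(C)B1OC(C)(C)C(C)(C)O1 | intermediate
4 | prop-2-yn-1-ol | OCC#C | starting material
5 | 4-ethenyl-2,5-dihydro-1,2-oxamagnesole (five-membered chelate O–Mg–CH=C(CH=CH2)–CH2) | C=CC1=C[Mg]OC1 | intermediate
6 | (2Z)-2-(chloromethylidene)but-3-en-1-ol | OC/C(=C\Cl)C=C | intermediate
7 | (2Z)-2-(chloromethylidene)but-3-enal | O=C/C(=C\Cl)C=C | intermediate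
8 | 2-{[(3Z,4R)-3-(chloromethylidene)-7-methylocta-1,6-dien-4-yl]oxy}-4,4,5,5-tetramethyl-1,3,2-dioxaborolane | CC(C)=CC[C@@H](OB1OC(C)(C)C(C)(C)O1)/C(=C\Cl)C=C | intermediate
9 | 2-{[(1R,2Z,3S,5S)-5-bromo-2-(2-bromoethylidene)-3-chloro-4,4-dimethylcyclohexyl]oxy}-4,4,5,5-tetramethyl-1,3,2-dioxaborolane | CC1(C)[C@@H](Br)C[C@@H](OB2OC(C)(C)C(C)(C)O2)/C(=C/CBr)[C@@H]1Cl | intermediate
10 | (1R,2Z,3S,5S)-5-bromo-2-(2-bromoethylidene)-3-chloro-4,4-dimethylcyclohexan-1-ol | CC1(C)[C@@H](Br)C[C@@H](O)/C(=C/CBr)[C@@H]1Cl | intermediate
11 | (1Z,2S,4S,6S)-4-bromo-1-(2-bromoethylidene)-2,6-dichloro-3,3-dimethylcyclohexane | CC1(C)[C@@H](Br)C[C@H](Cl)/C(=C/CBr)[C@@H]1Cl | target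

## Step count and risks

Total step count: 6. Longest linear sequence: 4 steps (1, 2, 5, 6 or 3, 4, 5, 6).

**Step 5 (most likely to fail).** Three things must work in one flask:
- enantioselective addition of a hindered α,α-disubstituted allylboronate to a conjugated, dimerisation-prone dienal;
- survival of the O–B bond as the only protection of the carbinol;
- cyclisation through the chlorine-bearing diene terminus with clean bromide return and the predicted facial and E/Z control.

Fallback: set out from 7 and take the sequence apart. Addition of 3 to 7 promoted by BF3·OEt2 at −78 °C with hydrolytic work-up gives racemic (3Z)-3-(chloromethylidene)-7-methylocta-1,6-dien-4-ol F1. MnO2 oxidation gives (3Z)-3-(chloromethylidene)-7-methylocta-1,6-dien-4-one F2. Reduction with BH3·SMe2 and (S)-1-methyl-3,3-diphenyltetrahydro-1H,3H-pyrrolo[1,2-c][1,3,2]oxazaborole (Corey–Bakshi–Shibata reduction, the dienyl group acting as the large substituent) gives (3Z,4R)-3-(chloromethylidene)-7-methylocta-1,6-dien-4-ol F3. TBSCl/imidazole gives tert-butyl{[(3Z,4R)-3-(chloromethylidene)-7-methylocta-1,6-dien-4-yl]oxy}dimethylsilane F4. The same Br2/SnBr4 cyclisation, now with a robust equatorial silyloxy group, gives tert-butyl{[(1R,2Z,3S,5S)-5-bromo-2-(2-bromoethylidene)-3-chloro-4,4-dimethylcyclohexyl]oxy}dimethylsilane F5. HF·pyridine in MeCN returns to the route at 10.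

**Step 6.** SN2 at a ring allylic carbinol flanked by an exocyclic alkene can leak into SN2', and the chloride can exchange with the primary allylic bromide.

Fallback: set out from 10 and accept the exchange on purpose. MsCl, s-collidine and excess LiCl in DMF at 0 °C convert 10, by way of (1R,2Z,3S,5S)-5-bromo-2-(2-bromoethylidene)-3-chloro-4,4-dimethylcyclohexyl methanesulfonate F6, into (1Z,2S,4S,6S)-4-bromo-2,6-dichloro-1-(2-chloroethylidene)-3,3-dimethylcyclohexane F7, with inversion at the carbinol carbon and complete Br-to-Cl exchange at the primary allylic carbon. A Finkelstein exchange with excess LiBr in acetone at 0–20 °C then replaces only the primary allylic chloride and comes back to the route at 11.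

**Step 3.** Direct electrophilic chlorination of the chelated alkenylmagnesium in the presence of the magnesium alkoxide may be inefficient (O-chlorination, over-oxidation).

Fallback: set out from 4, run the same copper-catalysed vinylmagnesiation and trap the chelate with Bu3SnCl to give (2Z)-2-[(tributylstannyl)methylidene]but-3-en-1-ol F8. Chlorodestannylation with CuCl2 (2.2 equiv) in THF at 0 °C proceeds with retention and returns to the route at 6.

## Further compounds

F1 | step 5 | racemic (3Z)-3-(chloromethylidene)-7-methylocta-1,6-dien-4-ol | CC(C)=CCC(O)/C(=C\Cl)C=C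
F2 | step 5 | (3Z)-3-(chloromethylidene)-7-methylocta-1,6-dien-4-one | CC(C)=CCC(=O)/C(=C\Cl)C=C
F3 | step 5 | (3Z,4R)-3-(chloromethylidene)-7-methylocta-1,6-dien-4-ol | CC(C)=CC[C@@H](O)/C(=C\Cl)C=C
F4 | step 5 | tert-butyl{[(3Z,4R)-3-(chloromethylidene)-7-methylocta-1,6-dien-4-yl]oxy}dimethylsilane | CC(C)=CC[C@@H](O[Si](C)(C)C(C)(C)C)/C(=C\Cl)C=C
F5 | step 5 | tert-butyl{[(1R,2Z,3S,5S)-5-bromo-2-(2-bromoethylidene)-3-chloro-4,4-dimethylcyclohexyl]oxy}dimethylsilane | CC1(C)[C@@H](Br)C[C@@H](O[Si](C)(C)C(C)(C)C)/C(=C/CBr)[C@@H]1Cl
F6 | step 6 | (1R,2Z,3S,5S)-5-bromo-2-(2-bromoethylidene)-3-chloro-4,4-dimethylcyclohexyl methanesulfonate | CC1(C)[C@@H](Br)C[C@@H](OS(C)(=O)=O)/C(=C/CBr)[C@@H]1Cl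
F7 | step 6 | (1Z,2S,4S,6S)-4-bromo-2,6-dichloro-1-(2-chloroethylidene)-3,3-dimethylcyclohexane | CC1(C)[C@@H](Br)C[C@H](Cl)/C(=C/CCl)[C@@H]1Cl
F8 | step 3 | (2Z)-2-[(tributylstannyl)methylidene]but-3-en-1-ol | OC/C(=C\[Sn](CCCC)(CCCC)CCCC)C=C
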